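The route rests on disconnecting the pyran O1–C2 bond of the upper (epioritin) unit: C2 is a benzylic carbinol carbon carrying ring B, and O1 is the ring A phenol oxygen on C8a, joined to it through C4a, C4 and C3. An intramolecular Mitsunobu etherification closes ring C of that unit and, by SN2 inversion, sets C2 cis to the C3 oxygen and trans to the C4 aryl, a contra-thermodynamic pattern. Its precursor is an open 1,3,3-triarylpropane with an anti 1,2-dioxygenated chain, whose C4 and C3 centres come from a Rh(acac)(C2H4)2/SEGPHOS-catalysed arylation of 7,8-bis(benzyloxy)coumarin and a trans-selective lactone oxygenation. The lower flavan-3,4-diol is then grown on ring D.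

Key step: step 11

Remark: the SMILES is read as a 2,3-cis-3,4-trans 4-arylflavan-3-ol (upper unit, 2R,3R,4S) joined through C4 to C6 of a 2,3-cis-3,4-trans flavan-3,4-diol (lower unit, 2R,3R,4S); ArD stands for 2,3-bis(benzyloxy)-4-[(tert-butyldimethylsilyl)oxy]-5-(1,3-dioxolan-2-yl)phenyl, the future ring D; open-chain atoms are also called by their future flavan locants; CIP descriptors of protected intermediates differ from those of the target at upper C4 only because benzylation changes the priority of the two aryl groups.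

Step 1
Reactants: 1 2,3,4-trihydroxybenzaldehyde
Product: 2 3,4-bis(benzyloxy)-2-hydroxybenzaldehyde
Conditions: BnBr (2 equiv), K2CO3, DMF, rt
Reagents that add atoms: benzyl bromide BrCc1ccccc1
Why: Williamson etherification; the 2-hydroxyl is locked in a hydrogen bond to the formyl group and its phenoxide is the least nucleophilic, so two equivalents of benzyl bromide should alkylate O-4 and O-3 and leave O-2 free.

Step 2
Reactants: 2 3,4-bis(benzyloxy)-2-hydroxybenzaldehyde
Product: 3 3,4-bis(benzyloxy)-5-bromo-2-hydroxybenzaldehyde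
Conditions: N-bromosuccinimide, MeCN, 0 °C
Reagents that add atoms: N-bromosuccinimide O=C1CCC(=O)N1Br
Why: Electrophilic aromatic bromination; C-5 is para to the free phenol and ortho to the 4-benzyloxy group, the only doubly activated open position, so bromine should enter at the carbon that later carries the interflavan bond.

Step 3
Reactants: 3 3,4-bis(benzyloxy)-5-bromo-2-hydroxybenzaldehyde
Product: 4 3,4-bis(benzyloxy)-5-bromo-2-[(tert-butyldimethylsilyl)oxy]benzaldehyde
Conditions: t-BuMe2SiCl, imidazole, DMF, rt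
Reagents that add atoms: tert-butyldimethylsilyl chloride CC(C)(C)[Si](C)(C)Cl
Why: Silyl ether formation masks the future ring D pyran oxygen with a group that fluoride removes in the presence of benzyl ethers.

Step 4
Reactants: 4 3,4-bis(benzyloxy)-5-bromo-2-[(tert-butyldimethylsilyl)oxy]benzaldehyde
Product: 5 2-{3,4-bis(benzyloxy)-5-bromo-2-[(tert-butyldimethylsilyl)oxy]phenyl}-1,3-dioxolane
Conditions: Me3SiOCH2CH2OSiMe3, Me3SiOTf (cat.), CH2Cl2, −78 to −20 °C
Reagents that add atoms: 1,2-bis(trimethylsilyloxy)ethane C[Si](C)(C)OCCO[Si](C)(C)C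
Why: Noyori acetalisation under aprotic, low-temperature conditions protects the aldehyde against the organolithium, hydride and Grignard steps without touching the aryl silyl ether.

Step 5
Reactants: 5 2-{3,4-bis(benzyloxy)-5-bromo-2-[(tert-butyldimethylsilyl)oxy]phenyl}-1,3-dioxolane
Product: 6 {2,3-bis(benzyloxy)-4-[(tert-butyldimethylsilyl)oxy]-5-(1,3-dioxolan-2-yl)phenyl}boronic acid (ArD–B(OH)2)
Conditions: n-BuLi, THF, −78 °C; B(OiPr)3; aq. NH4Cl
Reagents that add atoms: triisopropyl borate CC(C)OB(OC(C)C)OC(C)C; water O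
Why: Bromine–lithium exchange followed by borylation and hydrolysis; exchange at −78 °C should outrun attack on the acetal or the benzyl ethers.

Step 6
Reactants: 7 daphnetin (7,8-dihydroxy-2H-chromen-2-one)
Product: 8 7,8-bis(benzyloxy)-2H-chromen-2-one
Conditions: BnBr, K2CO3, DMF, 60 °C
Reagents that add atoms: benzyl bromide BrCc1ccccc1
Why: Williamson etherification of both phenols; the lactone oxygen, the future O1, is thereby the only ring A oxygen not carried as a benzyl ether.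

Step 7
Reactants: 8 7,8-bis(benzyloxy)-2H-chromen-2-one; 6 ArD–B(OH)2
Product: 9 (4R)-7,8-bis(benzyloxy)-4-ArD-chroman-2-one
Conditions: Rh(acac)(C2H4)2 (3 mol %), (S)-SEGPHOS, 6 (3 equiv), 1,4-dioxane/H2O 10:1, 60 °C
Reagents that add atoms: none
Why: Hayashi–Miyaura asymmetric conjugate addition, in which transmetalation from boron gives an Ar–Rh(SEGPHOS) species that inserts the coumarin C3=C4 bond before water protonates the oxa-π-allyl; the (S)-ligand, mirror image of the one that gives (R)-4-arylchroman-2-ones with simple arylboronic acids, should put the aryl on the face that becomes 4β (4R here because ArD outranks C4a), and the excess boronic acid offsets protodeboronation.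

Step 8
Reactants: 9 (4R)-7,8-bis(benzyloxy)-4-ArD-chroman-2-one
Product: 11 (3R,4R)-7,8-bis(benzyloxy)-4-ArD-3-(triethylsilyloxy)chroman-2-one (3,4-trans), via silyl ketene acetal 10 (not isolated)
Conditions: LiN(SiMe3)2, Et3SiCl, THF, −78 °C; then dimethyldioxirane, acetone/CH2Cl2, −78 to −20 °C
Reagents that add atoms: triethylsilyl chloride CC[Si](CC)(CC)Cl; dimethyldioxirane CC1(C)OO1
Why: Rubottom oxidation, in which the lactone enolate is O-silylated and dimethyldioxirane epoxidises the ketene acetal on the face anti to the pseudo-axial C4 aryl, the silyl group then shifting to the new oxygen, so the C3 oxygen should be set trans to the aryl (3R).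

Step 9
Reactants: 11 (3R,4R)-7,8-bis(benzyloxy)-4-ArD-3-(triethylsilyloxy)chroman-2-one
Product: 12 (3R,4R)-7,8-bis(benzyloxy)-4-ArD-3-(triethylsilyloxy)chroman-2-ol (lactol, both anomers)
Conditions: iBu2AlH (1.2 equiv), CH2Cl2, −78 °C; aq. Rochelle salt
Reagents that add atoms: none
Why: Partial reduction of a lactone; the tetrahedral aluminate is stable at −78 °C and should give the cyclic hemiacetal on work-up.

Step 10
Reactants: 12 (3R,4R)-7,8-bis(benzyloxy)-4-ArD-3-(triethylsilyloxy)chroman-2-ol; 13 4-(benzyloxy)phenylmagnesium bromide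
Product: 14 (1S,2R,3R)-1-[4-(benzyloxy)phenyl]-3-[3,4-bis(benzyloxy)-2-hydroxyphenyl]-3-ArD-2-(triethylsilyloxy)propan-1-ol (1,2-anti)
Conditions: 13 (3.5 equiv), THF, −78 to −20 °C; aq. NH4Cl
Reagents that add atoms: none
Why: Grignard addition to the hydroxy aldehyde tautomer of the lactol; with the non-chelating silyloxy group the Felkin–Anh mode (C–O anti to the incoming aryl, attack past H and not past the diarylmethyl group) should give the 1,2-anti carbinol (1S).

Step 11
Reactants: 14 (1S,2R,3R)-1-[4-(benzyloxy)phenyl]-3-[3,4-bis(benzyloxy)-2-hydroxyphenyl]-3-ArD-2-(triethylsilyloxy)propan-1-ol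
Product: 15 (2R,3R,4R)-7,8-bis(benzyloxy)-2-[4-(benzyloxy)phenyl]-4-ArD-3-(triethylsilyloxy)chromane (2,3-cis-3,4-trans)
Conditions: PPh3, DIAD, toluene, 0 °C to rt
Reagents that add atoms: none
Why: PPh3 and DIAD turn the benzylic C-1 hydroxyl of 14 into an oxyphosphonium leaving group while the betaine deprotonates the ring A phenol, the only acidic O–H present, and the phenoxide oxygen O1 displaces Ph3PO from C2 by SN2. The closest known reaction type is the intramolecular Mitsunobu etherification of 3-(2-hydroxyphenyl)-1-arylpropan-1-ols to 2-arylchromans. Ring C closes in the 6-exo-tet mode. C2 is set by inversion of the 1S carbinol, so the anti 1,2-dioxygenated chain becomes the 2,3-cis arrangement, which with the preset 3,4-trans relation gives the 2,4-trans diaryl pattern that an equilibrating cationic or quinone methide closure would not deliver. The step needs SN2 over SN1 and six- over five-membered closure: the silylated C3 oxygen can be neither activated nor act as a nucleophile, the ring D phenol is silylated and lies para to the tether, and the non-polar solvent and low temperature disfavour ionisation of the 4-benzyloxybenzylic oxyphosphonium.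

Step 12
Reactants: 15 (2R,3R,4R)-7,8-bis(benzyloxy)-2-[4-(benzyloxy)phenyl]-4-ArD-3-(triethylsilyloxy)chromane
Product: 16 3,4-bis(benzyloxy)-5-{(2R,3R,4R)-7,8-bis(benzyloxy)-2-[4-(benzyloxy)phenyl]-3-hydroxychroman-4-yl}-2-[(tert-butyldimethylsilyl)oxy]benzaldehyde
Conditions: 1 M aq. HCl, THF, 0 °C to rt
Reagents that add atoms: water O
Why: Acid hydrolysis should cleave the dioxolane and the triethylsilyl ether in one operation, while the aryl tert-butyldimethylsilyl ether and the benzyl ethers, more stable to dilute acid, survive.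

Step 13
Reactants: 17 3,4-bis(benzyloxy)benzaldehyde
Product: 18 1,2-bis(benzyloxy)-4-ethynylbenzene
Conditions: dimethyl (1-diazo-2-oxopropyl)phosphonate, K2CO3, MeOH, rt
Reagents that add atoms: dimethyl (1-diazo-2-oxopropyl)phosphonate CC(=O)C(=[N+]=[N-])P(=O)(OC)OC
Why: Ohira–Bestmann (Seyferth–Gilbert) homologation converts the aldehyde into the terminal alkyne that supplies lower C2, C3 and ring B.

Step 14
Reactants: 16 the aldehyde of step 12; 18 1,2-bis(benzyloxy)-4-ethynylbenzene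
Product: 19 (1R)-1-{3,4-bis(benzyloxy)-5-[(2R,3R,4R)-7,8-bis(benzyloxy)-2-(4-(benzyloxy)phenyl)-3-hydroxychroman-4-yl]-2-[(tert-butyldimethylsilyl)oxy]phenyl}-3-[3,4-bis(benzyloxy)phenyl]prop-2-yn-1-ol
Conditions: 18 (4 equiv), Et2Zn, toluene, reflux; then (R)-BINOL, Ti(OiPr)4, CH2Cl2, rt; then 16
Reagents that add atoms: none
Why: Catalytic asymmetric alkynylzinc addition to an aryl aldehyde under (R)-BINOL/Ti(OiPr)4 control; this catalyst enantiomer should deliver the alkynyl group to the Re face, the mirror of the Si-face sense of the (S)-BINOL system, setting the future lower C4 carbinol (R), while the free C3 hydroxyl only consumes one equivalent of RC≡CZnEt.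

Step 15
Reactants: 19 the propargylic alcohol of step 14
Product: 20 the (1R,2Z)-allylic alcohol, (1R,2Z)-1-{aryl as in 19}-3-[3,4-bis(benzyloxy)phenyl]prop-2-en-1-ol
Conditions: H2 (1 atm), Pd/CaCO3 poisoned with Pb(OAc)2 (Lindlar catalyst), quinoline, EtOAc, rt
Reagents that add atoms: none
Why: Lindlar semihydrogenation gives the Z-alkene by syn delivery of hydrogen; aryl benzyl ethers and the benzylic alcohol should not be reduced on Pd/CaCO3–Pb(OAc)2.

Step 16
Reactants: 20 the (1R,2Z)-allylic alcohol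
Product: 21 the threo cis-epoxy alcohol, (S)-{aryl as in 19}[(2R,3S)-3-(3,4-bis(benzyloxy)phenyl)oxiran-2-yl]methanol
Conditions: dimethyldioxirane, acetone, −40 to −20 °C
Reagents that add atoms: dimethyldioxirane CC1(C)OO1
Why: Hydroxyl-directed epoxidation of a Z-allylic alcohol; 1,3-allylic strain holds the carbinol hydrogen in the alkene plane and hydrogen bonding to the hydroxyl guides the neutral oxidant to one face, which should give the threo cis-epoxy alcohol carrying lower C3 and, before inversion, lower C2.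

Step 17
Reactants: 21 the threo cis-epoxy alcohol
Product: 23 (2R,3R,4S)-7,8-bis(benzyloxy)-2-[3,4-bis(benzyloxy)phenyl]-6-{(2R,3R,4R)-7,8-bis(benzyloxy)-2-[4-(benzyloxy)phenyl]-3-hydroxychroman-4-yl}chromane-3,4-diol, via epoxy phenol 22 (not isolated)
Conditions: Bu4NF, AcOH, THF, 0 °C; then Ti(OiPr)4, CH2Cl2, 0 °C to rt
Reagents that add atoms: none
Why: Buffered fluoride frees the ring D phenol without Payne rearrangement, and Ti(OiPr)4, bound to the carbinol and epoxide oxygens, directs the phenol to the distal benzylic epoxide carbon (C-3-selective opening of a 2,3-epoxy alcohol, 6-endo-tet) with inversion, which should give the 2,3-cis-3,4-trans flavan-3,4-diol.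

Step 18
Reactants: 23 the heptabenzyl ether of step 17
Product: 24 CNP0275688.1, (2R,3R,4S)-2-(3,4-dihydroxyphenyl)-6-[(2R,3R,4S)-3,7,8-trihydroxy-2-(4-hydroxyphenyl)chroman-4-yl]chromane-3,4,7,8-tetrol (epioritin-(4β→6)-epimesquitol-4β-ol pattern)
Conditions: H2 (1 atm), Pd(OH)2/C, THF/MeOH, rt, under argon on work-up
Reagents that add atoms: none
Why: Hydrogenolysis of the seven aryl benzyl ethers under neutral conditions; without acid the benzylic C4 hydroxyl and the cyclic benzylic O1–C2 ethers should be cleaved far more slowly than O-benzyl groups.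

Compound list
1 | 2,3,4-trihydroxybenzaldehyde | O=Cc1ccc(O)c(O)c1O | starting material
2 | 3,4-bis(benzyloxy)-2-hydroxybenzaldehyde | O=Cc1ccc(OCc2ccccc2)c(OCc2ccccc2)c1O | intermediate
3 | 3,4-bis(benzyloxy)-5-bromo-2-hydroxybenzaldehyde | O=Cc1cc(Br)c(OCc2ccccc2)c(OCc2ccccc2)c1O | intermediate
4 | 3,4-bis(benzyloxy)-5-bromo-2-[(tert-butyldimethylsilyl)oxy]benzaldehyde | O=Cc1cc(Br)c(OCc2ccccc2)c(OCc2ccccc2)c1O[Si](C)(C)C(C)(C)C | intermediate
5 | 2-{3,4-bis(benzyloxy)-5-bromo-2-[(tert-butyldimethylsilyl)oxy]phenyl}-1,3-dioxolane | Brc1cc(C2OCCO2)c(O[Si](C)(C)C(C)(C)C)c(OCc2ccccc2)c1OCc1ccccc1 | intermediate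
6 | {2,3-bis(benzyloxy)-4-[(tert-butyldimethylsilyl)oxy]-5-(1,3-dioxolan-2-yl)phenyl}boronic acid | OB(O)c1cc(C2OCCO2)c(O[Si](C)(C)C(C)(C)C)c(OCc2ccccc2)c1OCc1ccccc1 | intermediate
7 | daphnetin (7,8-dihydroxy-2H-chromen-2-one) | O=c1ccc2ccc(O)c(O)c2o1 | starting material
8 | 7,8-bis(benzyloxy)-2H-chromen-2-one | O=c1ccc2ccc(OCc3ccccc3)c(OCc3ccccc3)c2o1 | intermediate
9 | (4R)-7,8-bis(benzyloxy)-4-ArD-chroman-2-one | O=C1C[C@@H](c2cc(C3OCCO3)c(O[Si](C)(C)C(C)(C)C)c(OCc3ccccc3)c2OCc2ccccc2)c2ccc(OCc3ccccc3)c(OCc3ccccc3)c2O1 | intermediate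
10 | (4R)-7,8-bis(benzyloxy)-4-ArD-2-(triethylsilyloxy)-4H-chromene (silyl ketene acetal, not isolated) | CC[Si](CC)(CC)OC1=C[C@@H](c2cc(C3OCCO3)c(O[Si](C)(C)C(C)(C)C)c(OCc3ccccc3)c2OCc2ccccc2)c2ccc(OCc3ccccc3)c(OCc3ccccc3)c2O1 | intermediate
11 | (3R,4R)-7,8-bis(benzyloxy)-4-ArD-3-(triethylsilyloxy)chroman-2-one | O=C1[C@H](O[Si](CC)(CC)CC)[C@@H](c2cc(C3OCCO3)c(O[Si](C)(C)C(C)(C)C)c(OCc3ccccc3)c2OCc2ccccc2)c2ccc(OCc3ccccc3)c(OCc3ccccc3)c2O1 | intermediate
12 | (3R,4R)-7,8-bis(benzyloxy)-4-ArD-3-(triethylsilyloxy)chroman-2-ol (both anomers) | OC1[C@H](O[Si](CC)(CC)CC)[C@@H](c2cc(C3OCCO3)c(O[Si](C)(C)C(C)(C)C)c(OCc3ccccc3)c2OCc2ccccc2)c2ccc(OCc3ccccc3)c(OCc3ccccc3)c2O1 | intermediate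
13 | 4-(benzyloxy)phenylmagnesium bromide | Br[Mg]c1ccc(OCc2ccccc2)cc1 | starting material
14 | (1S,2R,3R)-1-[4-(benzyloxy)phenyl]-3-[3,4-bis(benzyloxy)-2-hydroxyphenyl]-3-ArD-2-(triethylsilyloxy)propan-1-ol | O[C@@H](c1ccc(OCc2ccccc2)cc1)[C@H](O[Si](CC)(CC)CC)[C@@H](c1cc(C2OCCO2)c(O[Si](C)(C)C(C)(C)C)c(OCc2ccccc2)c1OCc1ccccc1)c1ccc(OCc2ccccc2)c(OCc2ccccc2)c1O | intermediate
15 | (2R,3R,4R)-7,8-bis(benzyloxy)-2-[4-(benzyloxy)phenyl]-4-ArD-3-(triethylsilyloxy)chromane | C(c1ccccc1)Oc1ccc([C@H]2Oc3c(ccc(OCc4ccccc4)c3OCc3ccccc3)[C@H](c3cc(C4OCCO4)c(O[Si](C)(C)C(C)(C)C)c(OCc4ccccc4)c3OCc3ccccc3)[C@H]2O[Si](CC)(CC)CC)cc1 | intermediate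
16 | 3,4-bis(benzyloxy)-5-{(2R,3R,4R)-7,8-bis(benzyloxy)-2-[4-(benzyloxy)phenyl]-3-hydroxychroman-4-yl}-2-[(tert-butyldimethylsilyl)oxy]benzaldehyde | C(c1ccccc1)Oc1ccc([C@H]2Oc3c(ccc(OCc4ccccc4)c3OCc3ccccc3)[C@H](c3cc(C=O)c(O[Si](C)(C)C(C)(C)C)c(OCc4ccccc4)c3OCc3ccccc3)[C@H]2O)cc1 | intermediate
17 | 3,4-bis(benzyloxy)benzaldehyde | O=Cc1ccc(OCc2ccccc2)c(OCc2ccccc2)c1 | starting material
18 | 1,2-bis(benzyloxy)-4-ethynylbenzene | C#Cc1ccc(OCc2ccccc2)c(OCc2ccccc2)c1 | intermediate
19 | (1R)-propargylic alcohol from 16 and 18 (upper unit 2R,3R,4R) | C(c1ccccc1)Oc1ccc([C@H]2Oc3c(ccc(OCc4ccccc4)c3OCc3ccccc3)[C@H](c3cc([C@H](O)C#Cc4ccc(OCc5ccccc5)c(OCc5ccccc5)c4)c(O[Si](C)(C)C(C)(C)C)c(OCc4ccccc4)c3OCc3ccccc3)[C@H]2O)cc1 | intermediate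
20 | (1R,2Z)-allylic alcohol from 19 | C(c1ccccc1)Oc1ccc([C@H]2Oc3c(ccc(OCc4ccccc4)c3OCc3ccccc3)[C@H](c3cc([C@H](O)/C=C\c4ccc(OCc5ccccc5)c(OCc5ccccc5)c4)c(O[Si](C)(C)C(C)(C)C)c(OCc4ccccc4)c3OCc3ccccc3)[C@H]2O)cc1 | intermediate
21 | threo cis-epoxy alcohol: carbinol S, oxirane 2R,3S | C(c1ccccc1)Oc1ccc([C@H]2Oc3c(ccc(OCc4ccccc4)c3OCc3ccccc3)[C@H](c3cc([C@H](O)[C@H]4O[C@H]4c4ccc(OCc5ccccc5)c(OCc5ccccc5)c4)c(O[Si](C)(C)C(C)(C)C)c(OCc4ccccc4)c3OCc3ccccc3)[C@H]2O)cc1 | intermediate
22 | epoxy phenol: 21 without the silyl group (not isolated) | C(c1ccccc1)Oc1ccc([C@H]2Oc3c(ccc(OCc4ccccc4)c3OCc3ccccc3)[C@H](c3cc([C@H](O)[C@H]4O[C@H]4c4ccc(OCc5ccccc5)c(OCc5ccccc5)c4)c(O)c(OCc4ccccc4)c3OCc3ccccc3)[C@H]2O)cc1 | intermediate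
23 | heptabenzyl ether of the target: (2R,3R,4S)-7,8-bis(benzyloxy)-2-[3,4-bis(benzyloxy)phenyl]-6-{(2R,3R,4R)-7,8-bis(benzyloxy)-2-[4-(benzyloxy)phenyl]-3-hydroxychroman-4-yl}chromane-3,4-diol | C(c1ccccc1)Oc1ccc([C@H]2Oc3c(ccc(OCc4ccccc4)c3OCc3ccccc3)[C@H](c3cc4c(c(OCc5ccccc5)c3OCc3ccccc3)O[C@H](c3ccc(OCc5ccccc5)c(OCc5ccccc5)c3)[C@H](O)[C@H]4O)[C@H]2O)cc1 | intermediate
24 | CNP0275688.1, (2R,3R,4S)-2-(3,4-dihydroxyphenyl)-6-[(2R,3R,4S)-3,7,8-trihydroxy-2-(4-hydroxyphenyl)chroman-4-yl]chromane-3,4,7,8-tetrol | Oc1ccc([C@H]2Oc3c(ccc(O)c3O)[C@H](c3cc4c(c(O)c3O)O[C@H](c3ccc(O)c(O)c3)[C@H](O)[C@H]4O)[C@H]2O)cc1 | target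

Total step count: 18. Longest linear sequence: 16 steps (steps 1–5, 7–12 and 14–18).

Steps most likely to fail

Step 11 (key step). The oxyphosphonium at the 4-benzyloxybenzylic carbon may ionise, or lose a proton towards C3, before O1 attacks, so that inversion is lost and closure drifts to the more stable 2,3-trans epimer or to a styrene. The fallback carries ring B through the closure as a 4-bromophenyl group, which cannot stabilise a cation, and installs its oxygen afterwards. It sets out from lactol 12: 4-bromophenylmagnesium bromide (THF, −78 to −20 °C) gives (1S,2R,3R)-1-(4-bromophenyl)-3-[3,4-bis(benzyloxy)-2-hydroxyphenyl]-3-ArD-2-(triethylsilyloxy)propan-1-ol F1. The same Mitsunobu closure (PPh3, DIAD, toluene) gives (2R,3R,4R)-7,8-bis(benzyloxy)-2-(4-bromophenyl)-4-ArD-3-(triethylsilyloxy)chromane F2. C–O cross-coupling with benzyl alcohol (Pd2(dba)3, RockPhos, K3PO4, toluene, 90 °C) then turns the aryl bromide into the benzyl ether and comes back to the route at 15.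

Step 7. Insertion of the electron-rich 7-alkoxycoumarin into the Ar–Rh bond may be slow, so that hydrolysis of the hindered ortho-alkoxyaryl–Rh species (protodeboronation) consumes the boronic acid. The fallback separates carbon–carbon bond formation from the setting of C4. It sets out from 8 and 6: an oxidative Heck reaction (Pd(OAc)2, 1,10-phenanthroline, O2, DMF, 80 °C) gives 7,8-bis(benzyloxy)-4-ArD-2H-chromen-2-one F3. CuH-catalysed asymmetric conjugate reduction (Cu(OAc)2·H2O, the DTBM-SEGPHOS enantiomer that delivers hydride to the face giving the 4R lactone, (EtO)2MeSiH, t-BuOH, toluene) comes back at 9.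

Step 10. Facial selectivity may be poor because magnesium chelates between the aldehyde oxygen and the phenoxide or a benzyloxy group, so the Felkin–Anh mode no longer dominates; migration of the triethylsilyl group to the new alkoxide is a second pathway. The fallback sets C2 by a catalyst instead of by the substrate. It sets out from lactone 11: one equivalent of 13 at −78 °C opens the aryl lactone to (2R,3R)-1-[4-(benzyloxy)phenyl]-3-[3,4-bis(benzyloxy)-2-hydroxyphenyl]-3-ArD-2-(triethylsilyloxy)propan-1-one F4. Noyori–Ikariya transfer hydrogenation (RuCl[(R,R)-TsDPEN](p-cymene), HCO2H/Et3N, CH2Cl2, rt) should give the 1S carbinol and comes back at 14.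

Further compounds
F1 | step 11 | (1S,2R,3R)-1-(4-bromophenyl)-3-[3,4-bis(benzyloxy)-2-hydroxyphenyl]-3-ArD-2-(triethylsilyloxy)propan-1-ol | O[C@@H](c1ccc(Br)cc1)[C@H](O[Si](CC)(CC)CC)[C@@H](c1cc(C2OCCO2)c(O[Si](C)(C)C(C)(C)C)c(OCc2ccccc2)c1OCc1ccccc1)c1ccc(OCc2ccccc2)c(OCc2ccccc2)c1O
F2 | step 11 | (2R,3R,4R)-7,8-bis(benzyloxy)-2-(4-bromophenyl)-4-ArD-3-(triethylsilyloxy)chromane | Brc1ccc([C@H]2Oc3c(ccc(OCc4ccccc4)c3OCc3ccccc3)[C@H](c3cc(C4OCCO4)c(O[Si](C)(C)C(C)(C)C)c(OCc4ccccc4)c3OCc3ccccc3)[C@H]2O[Si](CC)(CC)CC)cc1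
F3 | step 7 | 7,8-bis(benzyloxy)-4-ArD-2H-chromen-2-one | O=c1cc(-c2cc(C3OCCO3)c(O[Si](C)(C)C(C)(C)C)c(OCc3ccccc3)c2OCc2ccccc2)c2ccc(OCc3ccccc3)c(OCc3ccccc3)c2o1
F4 | step 10 | (2R,3R)-1-[4-(benzyloxy)phenyl]-3-[3,4-bis(benzyloxy)-2-hydroxyphenyl]-3-ArD-2-(triethylsilyloxy)propan-1-one | O=C(c1ccc(OCc2ccccc2)cc1)[C@H](O[Si](CC)(CC)CC)[C@@H](c1cc(C2OCCO2)c(O[Si](C)(C)C(C)(C)C)c(OCc2ccccc2)c1OCc1ccccc1)c1ccc(OCc2ccccc2)c(OCc2ccccc2)c1O
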